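**Plan**

- Retrosynthesis: the furanone bonds C2–C1 and O–C10 are cut together (last step). Then C1 goes back to CH2OH and the C9–C10 epoxide to an (E)-alkene, the acetyl group (C3–C4) to a vinyl iodide, the C8–O ester to an alcohol, and finally C7–C8, C7=C11 and the C6–O ester are cut.
- Enabling feature: the ring O–C3=C2–C1(=O)–C10 is a 1,3-diketone (C1, C3) closed by its enol oxygen onto the α′-carbon C10, and the neighbouring C9 carries a free OH. C9–C10 can therefore be the epoxide of a glycidic ester (C1), a 1,2-dielectrophile that matches the methyl ketone C2H3–C3=O as a C,O-dinucleophile.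
- Forward: butenolide by ring-closing metathesis, then the α-methylene-γ-lactone by Barbier union with the C8–C10/C1 enal; ester, acetyl group and epoxy acid are installed on the open chain; the ten-membered carbocycle and the furanone ring close together at the end.
- Stereochemistry: C6 from a lipase resolution; C7 by addition anti to the C6 side chain; C8 by chair-type allylation followed by Mitsunobu inversion; C9/C10 by Sharpless epoxidation with D-(−)-diethyl tartrate, C10 then inverted in the last step. The Z-C4=C5 bond comes from trans-hydroalumination/iodination, the E-C9=C10 bond from a Wittig reaction.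

Key step: step 15

Remarks on the chemistry:
- Locants C1–C15 are germacrane locants of the target: C1 ketone, C2 furanone CH, C3 furanone C–O, C4=C5, C6 lactone O–CH, C7, C8 ester carbon, C9 carbinol, C10 quaternary carbon, C11=C13 exocyclic methylene, C12 lactone carbonyl, C14/C15 methyl groups on C10/C4.
- Assumption: the zinc allylation of step 9 passes through the closed chair transition state and gives the C8 epimer of the target configuration; step 10 is therefore run with inversion.
- Assumption: the lipase of step 3 acylates the (R)-alcohol faster (large iodoalkenyl against small vinyl group).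

**Route**

Step 1
Reactants: 1 acrolein
Product: 2 rac-hex-1-en-4-yn-3-ol
Conditions: CH3C≡CMgBr, THF, −78 to 0 °C; aqueous work-up
Reagents that add atoms: 1-propynylmagnesium bromide, CC#C[Mg]Br
Why: 1,2-Addition of the alkynyl Grignard reagent to the aldehyde gives the racemic propargylic alcohol that carries C4–C7 and C15.

Step 2
Reactants: 2 rac-hex-1-en-4-yn-3-ol
Product: 4 rac-(4Z)-5-iodohexa-1,4-dien-3-ol, via cyclic alkenylaluminate 3 (not isolated)
Conditions: NaAlH2(OCH2CH2OCH3)2, THF, 0 °C to rt; then I2, THF, −78 to 0 °C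
Reagents that add atoms: iodine, II
Why: Hydroxyl-directed trans-hydroalumination of the propargylic alcohol puts aluminium on the distal alkyne carbon inside a five-membered ring, and iodinolysis with retention should give the (Z)-iodoalkene (iodine cis to the carbinol carbon), which fixes the C4=C5 geometry.

Step 3
Reactants: 4 rac-(4Z)-5-iodohexa-1,4-dien-3-ol
Product: 5 (3S,4Z)-5-iodohexa-1,4-dien-3-ol
Conditions: immobilised Candida antarctica lipase B, vinyl acetate, hexane, 30 °C, run slightly beyond half conversion; chromatography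
Reagents that add atoms: none
Why: Lipase-catalysed kinetic resolution by enantioselective transesterification should acylate the (R)-alcohol and leave the (S)-alcohol, which sets C6.

Step 4
Reactants: 5 (3S,4Z)-5-iodohexa-1,4-dien-3-ol; 6 2-(bromomethyl)prop-2-enoic acid
Product: 7 (3S,4Z)-5-iodohexa-1,4-dien-3-yl 2-(bromomethyl)prop-2-enoate
Conditions: DCC, DMAP (cat.), CH2Cl2, −20 to 0 °C
Reagents that add atoms: none
Why: Carbodiimide (Steglich) esterification acylates the alcohol oxygen with retention at C6, the low temperature keeping DMAP away from the allylic bromide.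

Step 5
Reactants: 7 (3S,4Z)-5-iodohexa-1,4-dien-3-yl 2-(bromomethyl)prop-2-enoate
Product: 8 (5S)-3-(bromomethyl)-5-[(1Z)-2-iodoprop-1-en-1-yl]furan-2(5H)-one
Conditions: second-generation Grubbs catalyst RuCl2(=CHPh)(H2IMes)(PCy3) (cat.), CH2Cl2, 40 °C, dilute
Reagents that add atoms: none
Why: Ring-closing metathesis between the terminal vinyl group and the 1,1-disubstituted acrylate closes the butenolide with loss of ethene, the trisubstituted iodoalkene being too hindered to take part.

Step 6
Reactants: 9 1-[tert-butyl(dimethyl)silyl]oxypropan-2-one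
Product: 10 ethyl (2E)-4-[tert-butyl(dimethyl)silyl]oxy-3-methylbut-2-enoate
Conditions: Ph3P=CHCO2Et, toluene, 90 °C; chromatography
Reagents that add atoms: ethyl (triphenylphosphoranylidene)acetate, CCOC(=O)C=P(c1ccccc1)(c1ccccc1)c1ccccc1
Why: Wittig olefination of the α-silyloxy ketone with the stabilised ylide should favour the (E)-enoate (ester trans to CH2OSi), which fixes the C9=C10 geometry.

Step 7
Reactants: 10 ethyl (2E)-4-[tert-butyl(dimethyl)silyl]oxy-3-methylbut-2-enoate
Product: 11 (2E)-4-[tert-butyl(dimethyl)silyl]oxy-3-methylbut-2-en-1-ol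
Conditions: i-Bu2AlH, CH2Cl2, −78 °C
Reagents that add atoms: none
Why: Hydride reduction of the conjugated ester gives the allylic alcohol without touching the silyl ether or the alkene geometry.

Step 8
Reactants: 11 (2E)-4-[tert-butyl(dimethyl)silyl]oxy-3-methylbut-2-en-1-ol
Product: 12 (2E)-4-[tert-butyl(dimethyl)silyl]oxy-3-methylbut-2-enal
Conditions: MnO2, CH2Cl2, rt
Reagents that add atoms: none
Why: Manganese dioxide oxidises the allylic alcohol selectively to the (E)-enal without isomerisation.

Step 9
Reactants: 8 (5S)-3-(bromomethyl)-5-[(1Z)-2-iodoprop-1-en-1-yl]furan-2(5H)-one; 12 (2E)-4-[tert-butyl(dimethyl)silyl]oxy-3-methylbut-2-enal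
Product: 13 (4R,5S)-4-[(1S,2E)-4-{[tert-butyl(dimethyl)silyl]oxy}-1-hydroxy-3-methylbut-2-en-1-yl]-5-[(1Z)-2-iodoprop-1-en-1-yl]-3-methylideneoxolan-2-one
Conditions: Zn dust, THF/sat. aq NH4Cl, 0 °C to rt
Reagents that add atoms: none
Why: Barbier allylation in which the allylzinc from 8 adds through ring carbon C7 to the aldehyde in a closed chair transition state, anti to the C6 side chain (C7 trans to C6) and, with the ring-locked E-type allyl unit and the aldehyde substituent equatorial, with the crotyl-type anti outcome at C8 (epimeric to the target), the double bond moving to the exocyclic position.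

Step 10
Reactants: 13 Barbier alcohol (C8 epimer)
Product: 14 (1R,2E)-4-[tert-butyl(dimethyl)silyl]oxy-1-{(2S,3R)-2-[(1Z)-2-iodoprop-1-en-1-yl]-4-methylidene-5-oxooxolan-3-yl}-3-methylbut-2-en-1-yl 2-methylpropanoate
Conditions: i-PrCO2H, PPh3, DIAD, toluene, 0 °C to rt
Reagents that add atoms: 2-methylpropanoic acid, CC(C)C(=O)O
Why: Mitsunobu esterification displaces the activated C8 oxygen by isobutyrate with SN2 inversion, which installs the ester and corrects C8 in one operation.

Step 11
Reactants: 14 iodoalkene isobutyrate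
Product: 16 (1R,2E)-4-hydroxy-3-methyl-1-{(2R,3R)-4-methylidene-2-[(1Z)-2-methyl-3-oxobut-1-en-1-yl]-5-oxooxolan-3-yl}but-2-en-1-yl 2-methylpropanoate, via ethoxydiene 15 (not isolated)
Conditions: CH2=C(OEt)SnBu3, Pd2(dba)3 (cat.), AsPh3, CuI, DMF, rt; then 1 M aq HCl, THF, 0 °C to rt
Reagents that add atoms: tributyl(1-ethoxyvinyl)stannane, CCOC(=C)[Sn](CCCC)(CCCC)CCCC; water, O
Why: Stille coupling of the vinyl iodide proceeds with retention of the Z geometry, and aqueous acid then hydrolyses the enol ether to the methyl ketone and removes the primary silyl ether.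

Step 12
Reactants: 16 enone allylic alcohol
Product: 17 (S)-[(2R,3R)-3-(hydroxymethyl)-3-methyloxiran-2-yl]{(2R,3S)-4-methylidene-2-[(1Z)-2-methyl-3-oxobut-1-en-1-yl]-5-oxooxolan-3-yl}methyl 2-methylpropanoate
Conditions: Ti(OiPr)4, D-(−)-diethyl tartrate, t-BuOOH, 4 Å MS, CH2Cl2, −20 °C
Reagents that add atoms: tert-butyl hydroperoxide, CC(C)(C)OO
Why: Sharpless asymmetric epoxidation epoxidises only the alkene of the primary allylic alcohol, and with D-(−)-diethyl tartrate the (E)-2-methyl allylic alcohol should give the (2R,3R)-epoxy alcohol under reagent control, which sets C9 and C10.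

Step 13
Reactants: 17 epoxy alcohol
Product: 18 (2S,3R)-2-methyl-3-[(S)-{(2R,3S)-4-methylidene-2-[(1Z)-2-methyl-3-oxobut-1-en-1-yl]-5-oxooxolan-3-yl}(2-methylpropanoyloxy)methyl]oxirane-2-carboxylic acid
Conditions: TEMPO (cat.), PhI(OAc)2, MeCN/aqueous pH 7 buffer, rt
Reagents that add atoms: water, O
Why: Oxoammonium oxidation takes the primary alcohol through the aldehyde hydrate to the acid, and the quaternary C10 cannot epimerise.

Step 14
Reactants: 18 epoxy acid
Product: 19 pentafluorophenyl (2S,3R)-2-methyl-3-[(S)-{(2R,3S)-4-methylidene-2-[(1Z)-2-methyl-3-oxobut-1-en-1-yl]-5-oxooxolan-3-yl}(2-methylpropanoyloxy)methyl]oxirane-2-carboxylate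
Conditions: C6F5OH, DCC, CH2Cl2, 0 °C to rt
Reagents that add atoms: pentafluorophenol, Oc1c(F)c(F)c(F)c(F)c1F
Why: Carbodiimide coupling with the acidic phenol gives an isolable active ester that is reactive enough for enolate acylation.

Step 15
Reactants: 19 pentafluorophenyl glycidate
Product: 21 target CNP0265772.1, via ten-membered epoxy diketone 20 (not isolated)
Conditions: MgBr2·OEt2, i-Pr2NEt, CH2Cl2, high dilution (slow addition of 19), 0 °C to rt; then pH 7 buffer, 0 °C
Reagents that add atoms: none
Why: Proposed new method: MgBr2 binds the enone carbonyl so that i-Pr2NEt removes a proton only from the C2 methyl group (soft enolisation; the esters, the lactone and the non-enolisable glycidate stay untouched), the magnesium enolate is C-acylated by the pentafluorophenyl ester at C1 to give the ten-membered β-diketonate 20, and the enolate oxygen on C3 then opens the C9–C10 epoxide at C10 from the rear, leaving the C9 alkoxide. The closest known reactions are the amine/MgBr2 soft-enolisation acylation of ketones with activated esters to 1,3-diketones and the base-induced closure of 1,3-diketones with a leaving group on the α′-carbon to 3(2H)-furanones; new is their coupling in one ring-forming operation with an epoxide as the leaving group. The ten-membered carbocycle closes by 10-exo-trig attack of C2 on the exocyclic C1 carbonyl, and the furanone closes by 5-exo-tet O-alkylation at C10, the breaking C10–O bond lying outside the new ring. C10 is set by stereospecific inversion of the epoxide carbon installed in step 12 (10S in 19 to 10R in 21), C9 keeps the epoxide oxygen as its free hydroxyl with retention, and no other centre is touched. The step needs ring closure over oligomerisation (high dilution; the Z-C4=C5 bond and the trans-lactone fold the chain and magnesium bridges enolate and glycidate), C- over O-acylation (magnesium chelate), and attack at C10 instead of 6-endo attack at C9 (C10 is α to the new ketone, magnesium held between the C1 carbonyl oxygen and the epoxide oxygen polarises the C10–O bond in the plane of the forming ring, and the medium ring keeps the C3 oxygen next to C10). A cold neutral quench should limit 1,2-shift of the C8 isobutyryl group to the C9 alkoxide.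

**Compound list**

1 | acrolein (prop-2-enal) | C=CC=O | starting material
2 | rac-hex-1-en-4-yn-3-ol | C=CC(O)C#CC | intermediate
3 | sodium 2,2-bis(2-methoxyethoxy)-3-methyl-5-vinyl-2,5-dihydro-1,2-oxaaluminol-2-uide (cyclic alkenylaluminate, racemic, not isolated) | C=CC1C=C(C)[Al-](OCCOC)(OCCOC)O1.[Na+] | intermediate
4 | rac-(4Z)-5-iodohexa-1,4-dien-3-ol | C=CC(O)/C=C(/C)I | intermediate
5 | (3S,4Z)-5-iodohexa-1,4-dien-3-ol | C=C[C@H](O)/C=C(/C)I | intermediate
6 | 2-(bromomethyl)prop-2-enoic acid | C=C(CBr)C(=O)O | starting material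
7 | (3S,4Z)-5-iodohexa-1,4-dien-3-yl 2-(bromomethyl)prop-2-enoate | C=C[C@H](OC(=O)C(=C)CBr)/C=C(/C)I | intermediate
8 | (5S)-3-(bromomethyl)-5-[(1Z)-2-iodoprop-1-en-1-yl]furan-2(5H)-one | BrCC1=C[C@@H](/C=C(/C)I)OC1=O | intermediate
9 | 1-[tert-butyl(dimethyl)silyl]oxypropan-2-one | CC(=O)CO[Si](C)(C)C(C)(C)C | starting material
10 | ethyl (2E)-4-[tert-butyl(dimethyl)silyl]oxy-3-methylbut-2-enoate | CCOC(=O)/C=C(\C)CO[Si](C)(C)C(C)(C)C | intermediate
11 | (2E)-4-[tert-butyl(dimethyl)silyl]oxy-3-methylbut-2-en-1-ol | OC/C=C(\C)CO[Si](C)(C)C(C)(C)C | intermediate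
12 | (2E)-4-[tert-butyl(dimethyl)silyl]oxy-3-methylbut-2-enal | O=C/C=C(\C)CO[Si](C)(C)C(C)(C)C | intermediate
13 | (4R,5S)-4-[(1S,2E)-4-{[tert-butyl(dimethyl)silyl]oxy}-1-hydroxy-3-methylbut-2-en-1-yl]-5-[(1Z)-2-iodoprop-1-en-1-yl]-3-methylideneoxolan-2-one | C=C1C(=O)O[C@H](/C=C(/C)I)[C@H]1[C@@H](O)/C=C(\C)CO[Si](C)(C)C(C)(C)C | intermediate
14 | (1R,2E)-4-[tert-butyl(dimethyl)silyl]oxy-1-{(2S,3R)-2-[(1Z)-2-iodoprop-1-en-1-yl]-4-methylidene-5-oxooxolan-3-yl}-3-methylbut-2-en-1-yl 2-methylpropanoate | C=C1C(=O)O[C@H](/C=C(/C)I)[C@H]1[C@H](OC(=O)C(C)C)/C=C(\C)CO[Si](C)(C)C(C)(C)C | intermediate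
15 | (1R,2E)-4-[tert-butyl(dimethyl)silyl]oxy-1-{(2R,3R)-2-[(1Z)-3-ethoxy-2-methylbuta-1,3-dien-1-yl]-4-methylidene-5-oxooxolan-3-yl}-3-methylbut-2-en-1-yl 2-methylpropanoate (not isolated) | C=C1C(=O)O[C@H](/C=C(/C)C(=C)OCC)[C@H]1[C@H](OC(=O)C(C)C)/C=C(\C)CO[Si](C)(C)C(C)(C)C | intermediate
16 | (1R,2E)-4-hydroxy-3-methyl-1-{(2R,3R)-4-methylidene-2-[(1Z)-2-methyl-3-oxobut-1-en-1-yl]-5-oxooxolan-3-yl}but-2-en-1-yl 2-methylpropanoate | C=C1C(=O)O[C@H](/C=C(/C)C(C)=O)[C@H]1[C@H](OC(=O)C(C)C)/C=C(\C)CO | intermediate
17 | (S)-[(2R,3R)-3-(hydroxymethyl)-3-methyloxiran-2-yl]{(2R,3S)-4-methylidene-2-[(1Z)-2-methyl-3-oxobut-1-en-1-yl]-5-oxooxolan-3-yl}methyl 2-methylpropanoate | C=C1C(=O)O[C@H](/C=C(/C)C(C)=O)[C@H]1[C@H](OC(=O)C(C)C)[C@H]2O[C@]2(C)CO | intermediate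
18 | (2S,3R)-2-methyl-3-[(S)-{(2R,3S)-4-methylidene-2-[(1Z)-2-methyl-3-oxobut-1-en-1-yl]-5-oxooxolan-3-yl}(2-methylpropanoyloxy)methyl]oxirane-2-carboxylic acid | C=C1C(=O)O[C@H](/C=C(/C)C(C)=O)[C@H]1[C@H](OC(=O)C(C)C)[C@H]2O[C@]2(C)C(=O)O | intermediate
19 | pentafluorophenyl ester of 18 | C=C1C(=O)O[C@H](/C=C(/C)C(C)=O)[C@H]1[C@H](OC(=O)C(C)C)[C@H]2O[C@]2(C)C(=O)Oc3c(F)c(F)c(F)c(F)c3F | intermediate
20 | (6R,7S,8S,9R,10S)-9,10-epoxy-8-(2-methylpropanoyloxy)-1,3-dioxogermacra-4Z,11(13)-dien-12,6-olide (formed in step 15 as its bromomagnesium enolate, not isolated) | C=C1C(=O)O[C@@H]2/C=C(/C)C(=O)CC(=O)[C@@]3(C)O[C@@H]3[C@@H](OC(=O)C(C)C)[C@@H]12 | intermediate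
21 | (6R,7S,8S,9R,10R)-9-hydroxy-8-(2-methylpropanoyloxy)-1-oxo-3,10-epoxygermacra-2,4Z,11(13)-trien-12,6-olide (CNP0265772.1) | C=C1C(=O)O[C@@H]2/C=C(/C)C3=CC(=O)[C@](C)(O3)[C@H](O)[C@@H](OC(=O)C(C)C)[C@@H]12 | target

**Count and risks**

Total steps: 15. Longest linear sequence: 12 steps (steps 1–5 and 9–15).

Steps most likely to fail:

1. Step 15 (proposed new method). The medium-ring closure may lose to intermolecular acylation. Bromide may open the epoxide before the enolate oxygen arrives. After closure, the isobutyryl group may shift to the C9 alkoxide, or the C9–C10 bond may cleave by retro-aldol reaction. Fallback: it sets out from 17 and returns at 20. Dess–Martin oxidation of 17 gives the epoxy aldehyde F1. The methyl ketone of F1 is enolised with (c-C6H11)2BCl/Et3N at −78 °C under high dilution, and the boron enolate adds to the non-enolisable aldehyde in an intramolecular aldol reaction to give the ten-membered β-hydroxy ketone F2. A second Dess–Martin oxidation gives the β-diketone 20, which should close to 21 on brief exposure to DBU in CH2Cl2, the known O-alkylative closure of 1,3-diketones with a leaving group on the α′-carbon.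

2. Step 10. Stereospecificity may be lost through ionisation of the allylic oxyphosphonium ion (SN1 or SN2′ leakage) or elimination toward C7, or the allylation of step 9 may not follow the assumed chair transition state. Fallback: it sets out from 8 and returns at 14. Zinc-mediated stannylation of 8 (Bu3SnCl, Zn, THF/aq NH4Cl) gives the allylstannane F3. BF3·OEt2-promoted addition of F3 to aldehyde 12 at −78 °C passes through an open antiperiplanar transition state, which is syn-selective whatever the allyl geometry, and should give the C8-epimeric alcohol F4 with the target configuration at C8. Plain acylation with isobutyryl chloride, pyridine and DMAP (retention) then gives 14.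

3. Step 11. The alkenylpalladium intermediate may insert into the exocyclic methylene (Heck-type cyclisation), zerovalent palladium may ionise the allylic isobutyrate, and the enone may isomerise from Z to E during the acid hydrolysis. Fallback: it sets out from 14 and returns at 16. Nozaki–Hiyama–Kishi coupling of the vinyl iodide with acetaldehyde (CrCl2, catalytic NiCl2, DMF) gives the allylic alcohol F5 as a mixture at the new carbinol. Dess–Martin oxidation gives the enone silyl ether F6, and HF·pyridine in THF removes the silyl group to give 16.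

Further compounds
F1 | step 15 | (S)-[(2R,3S)-3-formyl-3-methyloxiran-2-yl]{(2R,3S)-4-methylidene-2-[(1Z)-2-methyl-3-oxobut-1-en-1-yl]-5-oxooxolan-3-yl}methyl 2-methylpropanoate | C=C1C(=O)O[C@H](/C=C(/C)C(C)=O)[C@H]1[C@H](OC(=O)C(C)C)[C@H]2O[C@]2(C)C=O
F2 | step 15 | C1-hydroxy analogue of 20 (9,10-epoxy-1-hydroxy-8-(2-methylpropanoyloxy)-3-oxogermacra-4Z,11(13)-dien-12,6-olide, both C1 epimers, other centres as in 20) | C=C1C(=O)O[C@@H]2/C=C(/C)C(=O)CC(O)[C@@]3(C)O[C@@H]3[C@@H](OC(=O)C(C)C)[C@@H]12
F3 | step 10 | (5S)-5-[(1Z)-2-iodoprop-1-en-1-yl]-3-[(tributylstannyl)methyl]furan-2(5H)-one | CCCC[Sn](CCCC)(CCCC)CC1=C[C@@H](/C=C(/C)I)OC1=O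
F4 | step 10 | (4R,5S)-4-[(1R,2E)-4-{[tert-butyl(dimethyl)silyl]oxy}-1-hydroxy-3-methylbut-2-en-1-yl]-5-[(1Z)-2-iodoprop-1-en-1-yl]-3-methylideneoxolan-2-one | C=C1C(=O)O[C@H](/C=C(/C)I)[C@H]1[C@H](O)/C=C(\C)CO[Si](C)(C)C(C)(C)C
F5 | step 11 | (1R,2E)-4-[tert-butyl(dimethyl)silyl]oxy-1-{(2R,3R)-2-[(1Z)-3-hydroxy-2-methylbut-1-en-1-yl]-4-methylidene-5-oxooxolan-3-yl}-3-methylbut-2-en-1-yl 2-methylpropanoate (both carbinol epimers) | C=C1C(=O)O[C@H](/C=C(/C)C(C)O)[C@H]1[C@H](OC(=O)C(C)C)/C=C(\C)CO[Si](C)(C)C(C)(C)C
F6 | step 11 | (1R,2E)-4-[tert-butyl(dimethyl)silyl]oxy-3-methyl-1-{(2R,3R)-4-methylidene-2-[(1Z)-2-methyl-3-oxobut-1-en-1-yl]-5-oxooxolan-3-yl}but-2-en-1-yl 2-methylpropanoate | C=C1C(=O)O[C@H](/C=C(/C)C(C)=O)[C@H]1[C@H](OC(=O)C(C)C)/C=C(\C)CO[Si](C)(C)C(C)(C)C
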